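With rising temperature a flask gets more exposure x in its 3.0 h, where x is the first-order constant k of the starting material (pseudo-first-order, the catalyst staying constant) times the time, so that a fraction e^(−x) of the charge stays unreacted.

| flask | starting material | catalyst | temperature | remark | time |
|---|---|---|---|---|---|
| north-west | 10 mM | 10 µM | 66 °C | run made earlier |  |
| north | 15 mM | 10 µM | 91 °C | run made earlier |  |
| south | 20 mM | 5 µM | 66 °C | run made earlier |  |
| winter | 20 mM | 10 µM | 70 °C |  | 3.0 h |
| spring | 20 mM | 10 µM | 85 °C |  | 3.0 h |
| noon | 20 mM | 10 µM | 55 °C |  | 3.0 h |
| autumn | 20 mM | 10 µM | 100 °C |  | 3.0 h |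

north-west run (percent of the starting material charged)

| time / h | target / % | isomer of the product / % |
|---|---|---|
| 0.417 | 22 | 0 |
| 0.833 | 35 | 0 |
| 1.33 | 47 | 0 |
| 1.50 | 53 | 0 |
| 2.00 | 61 | 0 |
| 2.50 | 67 | 2 |
| 3.00 | 72 | 0 |

north run (percent of the starting material charged)

| time / min | target / % | isomer of the product / % |
|---|---|---|
| 5.00 | 13 | 0 |
| 8.00 | 20 | 2 |
| 10.0 | 24 | 0 |
| 20.0 | 38 | 4 |
| 30.0 | 49 | 1 |
| 40.0 | 62 | 3 |
| 60.0 | 69 | 2 |

south run (percent of the starting material charged)

| time / h | target / % | isomer of the product / % |
|---|---|---|
| 0.250 | 6 | 1 |
| 0.417 | 8 | 0 |
| 0.833 | 20 | 2 |
| 1.50 | 32 | 0 |
| 3.00 | 51 | 0 |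

(each reading ± 2 percentage points)

1. the flask that comes out highest in share of target in all that became target or isomer of the product or over-reaction product, or "all alike" when all lie within 1.5 percentage points (winter / spring / noon / autumn / all alike)
2. share of target in all that became target or isomer of the product or over-reaction product, winter
3. share of target in all that became target or isomer of the product or over-reaction product, spring
4. share of target in all that became target or isomer of the product or over-reaction product, noon
5. share of target in all that became target or isomer of the product or over-reaction product, autumn

- in a conversion other conformer counts as not yet reacted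

Early readings, where little target can have been lost, give k as read values: 0.517 /h in the north-west run at 66 °C and 1.65 /h in the north run at 91 °C, hence a read activation energy of 47.6 kJ/mol. The south run, with half the catalyst and twice the starting material of north-west, reads 0.268 /h, half the north-west constant, which fits a k proportional to the catalyst and independent of the charge, although both settings differ between these two runs.

The zero of the scale is the loss-free curve, on which target equals the 1 − e^(−x) converted. At its last reading the north run has x = 1.65, so that curve promises 80.7%, yet target and isomer of the product together read 9.7 percentage points less. That gap, divided by the area x − (1 − e^(−x)) under the loss-free curve, gives the selectivity factor κ, the constant for using up target over the constant for making it: 0.116. It is one reading with its scatter, held fixed here for all four flasks, and the target then follows P = (e^(−κx) − e^(−x))/(1 − κ), with the small isomer set aside.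

In autumn k comes to 2.41 /h, which is the starting slope of the target curve. On this reckoning the knee of the autumn curve lies at x = 2.44, reached after 1.01 h at a peak of 75.4%, and the curve later sinks with a first-order constant of 0.279 /h, to 48.9% at 3.0 h. On the same reckoning noon (x = 0.881) and winter (x = 1.89) stop before the knee, while spring (x = 3.80) passes it. Dividing P by the converted part, this reckoning gives winter 86.9%, spring 71.9%, autumn 49.0% and noon 94.4%, the highest of the four.

The forecast also named noon but stood higher than this reckoning in each flask, with winter 98.8%, spring 97%, noon 99.5% and autumn 93.5%, holding that “selectivity falls with temperature”.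

The flask noon comes out highest at 97.7%, followed by winter at 92.5%, spring at 78.4% and autumn at 50.8%.

    catalyst + other conformer → catalyst + isomer of the product (k = 9200 /M/min, Ea = 41.0 kJ/mol)
    starting material ⇌ other conformer (K = 0.170, k = 0.00210 /min, Ea = 111 kJ/mol, ΔH = −30.0 kJ/mol)
    catalyst + target → catalyst + over-reaction product (k = 410 /M/min, Ea = 68.0 kJ/mol)
    starting material + catalyst → catalyst + target (k = 3800 /M/min, Ea = 46.0 kJ/mol)
    (constants at 100 °C)

With the step from target to over-reaction product struck out, autumn stands at 95.4%. The same κ at x = 3.61 gives autumn 71.4% of target at 1.50 h, where the flask holds 70.5%. For a flask like autumn but kept at 75 °C, with x = 2.40, κ gives a share of 82.9%, and that flask gives 89.1%.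

(The readings were generated by integration with constants of no real substance.)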